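(The runs are calculated with made-up constants; scatter was added.)

In a one-step world catalyst intermediate C hands over target at a rate proportional to its own amount (first order), and the flask is one constant times one amount.

in all of them: starting material 20 mM; free catalyst 15 mol% (in portions, 4)
- beta: reagent 0.50 equiv; capture agent 0.27 mM; run made earlier; portions every 20 h
- alpha: reagent 0.50 equiv; capture agent 0.60 mM; run made earlier; portions every 20 h
- theta: reagent 0.75 equiv; capture agent 0.40 mM; run made earlier; portions every 20 h
- flask: reagent 0.500 equiv; capture agent 0.400 mM; the portions of free catalyst follow each other after 20 h, the first at the start; time 3.0 d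

- beta (time / d: target / %, starting material / %, catalyst intermediate C / %): 0.208: 0.5, 99.4, 0.6; 0.333: 0.4, 98.5, 0.7; 0.417: 1.4, 98.4, 0.8; 0.625: 2.0, 97.1, 1.1; 1.04: 4.0, 94.6, 1.1; 1.67: 9.5, 89.2, 1.3; 2.50: 18.5, 79.3, 2.1
- alpha (time / d: target / %, starting material / %, catalyst intermediate C / %): 0.333: 0.3, 98.7, 0.7; 0.625: 1.8, 97.0, 0.4; 1.04: 3.5, 95.2, 1.0; 1.25: 5.0, 93.3, 1.5; 1.67: 7.7, 90.8, 1.5; 2.08: 11.6, 86.8, 2.1; 2.50: 16.5, 81.6, 1.7
- theta (time / d: target / %, starting material / %, catalyst intermediate C / %): 0.208: 0.4, 98.8, 0.7; 0.625: 1.7, 96.8, 0.9; 1.04: 4.2, 94.3, 1.0; 1.67: 10.0, 88.5, 1.4; 2.50: 19.7, 78.0, 1.8

(scatter of a reading: 0.3 percentage points)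

- what was read earlier has a scatter of 0.3 percentage points, one standard deviation
- steps under discussion: reagent + free catalyst -> catalyst intermediate A; catalyst intermediate A <-> catalyst intermediate B; starting material + catalyst intermediate B <-> catalyst intermediate C; catalyst intermediate C -> by-product + catalyst intermediate D; catalyst intermediate D -> free catalyst + target; catalyst intermediate A + capture agent -> trapped intermediate

- amount of target in the flask at 3.0 d, in percent of the starting material charged
- amount of starting material in the flask at 3.0 d, in percent of the starting material charged
- amount of catalyst intermediate C in the flask at 3.0 d, in percent of the starting material charged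

I read that constant in beta, alpha and theta over the window of 0.830 d that ends at 2.50 d, which lies between two portions. Target gains 9.2 percentage points per run there, while catalyst intermediate C averages 1.63%. That gives 6.76 /d, my turnover constant, the target made per day per point of catalyst intermediate C. It is a reading, with the scatter of 0.3 points in each amount behind it.

First I use this step by itself. I hold catalyst intermediate C at 1.87%, the mean of the three readings at 2.50 d. The remaining 0.500 d then adds 6.3 points, so beta's 18.5% becomes 24.8%.

Next I let the amount move. On average it rose 0.47 points in the window. I assume the last portion keeps that pace, so it ends near 2.15%, and target gains 0.48 points more.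

Then I add the capture agent. Between beta and alpha, target at 2.50 d differs by 2 points. Interpolating to 0.400 mM, I estimate the flask's target at 2.50 d as 17.7%, which is less than beta's.

My reckoning is 24.5% of target, and the balance leaves 73.4% of starting material.

The forecast gives 24.5%, 73.2% and 2.3%, holding that “Capture agent mainly costs early catalyst”.

The flask gives 23.7% of target, 74.0% of starting material and 2.28% of catalyst intermediate C.

    reagent + free catalyst → catalyst intermediate A (k = 30.0 /M/h)
    catalyst intermediate A ⇌ catalyst intermediate B (K = 2.70, k = 0.270 /h)
    starting material + catalyst intermediate B ⇌ catalyst intermediate C (K = 750 /M, k = 15.0 /M/h)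
    catalyst intermediate C → by-product + catalyst intermediate D (k = 0.240 /h)
    catalyst intermediate D → free catalyst + target (k = 21.0 /h)
    catalyst intermediate A + capture agent → trapped intermediate (k = 120 /M/h)

Target stands there partly through the portioned catalyst and the hour of reading together: with the portioning taken away and the catalyst charged at once, the flask gives 38.3%, and with the early reading taken away and replaced by one at 30.0 d, it gives 48.0%. In this flask's last 0.500 d, my turnover constant times the mean amount of catalyst intermediate C makes 7.1 points, against 6.1 points gained. The same flask left until 5.0 d ends with 0.925% of catalyst intermediate C. The constant and the mean of the two end amounts then give 22 points more target, so 45.7%, against the 42.7% it holds.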